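**Plan**
1. Oxepine numbering: O1, C2 (quaternary), C3H2, C4H2, C5H=C6, C7H2. The retrosynthesis cuts, in order: the side-chain coumarate C(=O)–O bond, the ring bond C2–C3, the ether bond O1–C7, and the sp2–sp3 bond between C6 and the side chain.
2. Enabling feature: CO2H–C2–CH2–C(=O)Ar is a 4-aryl-4-oxobutanoic acid. It can be folded into a 5-aryl-furan-2-one ring. The conjugate base of that ring is an aromatic 2-furanolate whose nucleophilic α-carbon is C2 and already carries O1.
3. Forward, the first ring is a racemic 5-aryl-3-hydroxyfuran-2(5H)-one made from 2,5-dihydroxybenzaldehyde. The C3–C7 unit comes from 5,6-dihydro-2H-pyran-2-one, whose six-membered ring locks C4 and C7 cis on C5=C6 before it is reduced open to a dibromide.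
4. O-Alkylation joins the halves at O1–C7 through the allylic bromide only. The remaining C3–Br then closes the oxepine on C2 as a spirocycle. A Mitsunobu reaction adds p-coumaric acid. Aqueous acid finally opens the helper enol lactone to CO2H plus aryl ketone and removes the MOM groups.
5. Stereochemistry: C2 is set in the ring closure by a chiral ammonium ion pair, and both enantiomers of the precursor converge on one achiral furanolate. The side-chain E alkene comes from SeO2 oxidation, the ring alkene from the lactone, and the E coumarate is bought.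

Key step: step 11

Remark 1: the sense of induction of the ion-pair catalyst cannot be derived from first principles. Of the pseudo-enantiomeric cinchonine- and cinchonidine-derived salts, the one that favours the (5R)-spirocycle is meant.
Remark 2: "furanone C5" is the aryl-bearing carbon of the five-membered ring. Compounds 5–9 and 20 are racemic there, so their SMILES carry no descriptor at that atom.

Step 1
Reactants: 1 2,5-dihydroxybenzaldehyde
Product: 2 2,5-bis(methoxymethoxy)benzaldehyde
Conditions: MOMCl, i-Pr2NEt, CH2Cl2, 0 °C to rt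
Reagents that add atoms: chloromethyl methyl ether (MOMCl), COCCl
Why: Standard O-alkylation of phenols to MOM acetals, which survive zinc, osmium, carbonate bases and fluoride and leave under the same aqueous acid that opens the enol lactone at the end.

Step 2
Reactants: 2 2,5-bis(methoxymethoxy)benzaldehyde; 3 ethyl 2-(bromomethyl)acrylate
Product: 6 5-[2,5-bis(methoxymethoxy)phenyl]-3-methylidenedihydrofuran-2(3H)-one (racemic), via allylzinc bromide 4 (not isolated), via bromozinc alkoxide 5 (not isolated)
Conditions: Zn dust, THF, 50 °C; then sat. aq NH4Cl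
Reagents that add atoms: none
Why: Dreiding–Schmidt reaction, in which the 2-(ethoxycarbonyl)allylzinc adds to the aldehyde and the zinc alkoxide lactonises on the ester in situ; the benzylic stereocentre may form racemic because step 11 erases it.

Step 3
Reactants: 6 5-[2,5-bis(methoxymethoxy)phenyl]-3-methylidenedihydrofuran-2(3H)-one
Product: 9 5-[2,5-bis(methoxymethoxy)phenyl]-3-hydroxyfuran-2(5H)-one (racemic isotetronic acid), via diol 7 (not isolated), via keto lactone 8 (not isolated)
Conditions: OsO4 (2 mol %), NMO, acetone–H2O, rt; extractive work-up; then NaIO4/SiO2, CH2Cl2, rt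
Reagents that add atoms: osmium tetroxide, O=[Os](=O)(=O)=O (oxygen carrier, regenerated by N-methylmorpholine N-oxide, C[N+]1([O-])CCOCC1)
Why: Upjohn dihydroxylation followed by periodate glycol cleavage excises the exocyclic CH2 and the α-keto lactone tautomerises to the enol; osmium is removed before the oxidisable enol appears, and ozone is avoided because the dialkoxyarene would compete with the electron-poor alkene.

Step 4
Reactants: 10 5,6-dihydro-2H-pyran-2-one
Product: 12 3-bromo-5,6-dihydro-2H-pyran-2-one, via trans-dibromide 11 (not isolated)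
Conditions: Br2, CH2Cl2, 0 °C to rt; then Et3N, 0 °C to rt
Reagents that add atoms: bromine, BrBr
Why: Bromine addition followed by dehydrobromination, in which the amine removes the acidic α-hydrogen and expels the β-bromide, so that bromine stays on the α-carbon (the future C6).

Step 5
Reactants: 12 3-bromo-5,6-dihydro-2H-pyran-2-one; 13 5-bromo-2-methylpent-2-ene
Product: 15 3-(4-methylpent-3-en-1-yl)-5,6-dihydro-2H-pyran-2-one, via homoprenylzinc bromide 14 (not isolated)
Conditions: 13, Zn dust, LiCl, THF, 50 °C; then 12, PdCl2(dppf) (3 mol %), THF, rt to 40 °C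
Reagents that add atoms: none
Why: Negishi coupling, in which zerovalent palladium adds to the C–Br bond of the α-bromo enoate and the wide-bite-angle dppf ligand favours reductive elimination over β-hydride elimination, so the sp2–sp3 bond forms with the ring-locked alkene untouched.

Step 6
Reactants: 15 3-(4-methylpent-3-en-1-yl)-5,6-dihydro-2H-pyran-2-one
Product: 16 3-[(3E)-5-hydroxy-4-methylpent-3-en-1-yl]-5,6-dihydro-2H-pyran-2-one
Conditions: SeO2 (0.3 equiv), t-BuOOH, CH2Cl2, 0 °C to rt
Reagents that add atoms: tert-butyl hydroperoxide, CC(C)(C)OO (oxygen delivered through selenium dioxide, O=[Se]=O)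
Why: Riley allylic oxidation (ene reaction, then [2,3]-shift) attacks the electron-rich trisubstituted alkene rather than the electron-poor enoate and hydroxylates the methyl group trans to the chain, which sets the E allylic alcohol.

Step 7
Reactants: 16 3-[(3E)-5-hydroxy-4-methylpent-3-en-1-yl]-5,6-dihydro-2H-pyran-2-one
Product: 17 3-[(3E)-5-(tert-butyldimethylsilyloxy)-4-methylpent-3-en-1-yl]-5,6-dihydro-2H-pyran-2-one
Conditions: TBSCl, imidazole, CH2Cl2, rt
Reagents that add atoms: tert-butyldimethylsilyl chloride (TBSCl), CC(C)(C)[Si](C)(C)Cl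
Why: Standard silylation that keeps this hydroxyl apart from the two released in step 8 and withstands i-Bu2AlH, Appel conditions and carbonate bases.

Step 8
Reactants: 17 3-[(3E)-5-(tert-butyldimethylsilyloxy)-4-methylpent-3-en-1-yl]-5,6-dihydro-2H-pyran-2-one
Product: 18 (2Z)-2-[(3E)-5-(tert-butyldimethylsilyloxy)-4-methylpent-3-en-1-yl]pent-2-ene-1,5-diol
Conditions: i-Bu2AlH (4.5 equiv), CH2Cl2, −78 to 0 °C; aq potassium sodium tartrate
Reagents that add atoms: none
Why: Exhaustive 1,2-reduction of the α,β-unsaturated lactone gives the ene-diol, whose Z geometry (C4 and C7 cis) is inherited from the six-membered ring.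

Step 9
Reactants: 18 (2Z)-2-[(3E)-5-(tert-butyldimethylsilyloxy)-4-methylpent-3-en-1-yl]pent-2-ene-1,5-diol
Product: 19 tert-butyl{[(2E,6Z)-9-bromo-6-(bromomethyl)-2-methylnona-2,6-dien-1-yl]oxy}dimethylsilane
Conditions: PPh3, CBr4, 2,6-lutidine, CH2Cl2, −20 to 0 °C (diol added to the preformed reagent)
Reagents that add atoms: carbon tetrabromide, BrC(Br)(Br)Br
Why: Double Appel reaction under neutral conditions; adding the diol to excess reagent activates both hydroxyls at once, so that bromide displacement outruns cyclic ether formation, and the low temperature keeps the allylic bromide geometrically intact.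

Step 10
Reactants: 9 5-[2,5-bis(methoxymethoxy)phenyl]-3-hydroxyfuran-2(5H)-one; 19 tert-butyl{[(2E,6Z)-9-bromo-6-(bromomethyl)-2-methylnona-2,6-dien-1-yl]oxy}dimethylsilane
Product: 20 3-{[(2Z)-5-bromo-2-[(3E)-5-(tert-butyldimethylsilyloxy)-4-methylpent-3-en-1-yl]pent-2-en-1-yl]oxy}-5-[2,5-bis(methoxymethoxy)phenyl]furan-2(5H)-one (racemic)
Conditions: K2CO3, acetone, 0 °C to rt
Reagents that add atoms: none
Why: Williamson-type O-alkylation of an enol of phenol-like acidity, in which the allylic bromide reacts far faster in SN2 than the homoallylic one, so only O1–C7 forms; any spirocycle formed early is a different compound and is removed by chromatography.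

Step 11
Reactants: 20 3-{[(2Z)-5-bromo-2-[(3E)-5-(tert-butyldimethylsilyloxy)-4-methylpent-3-en-1-yl]pent-2-en-1-yl]oxy}-5-[2,5-bis(methoxymethoxy)phenyl]furan-2(5H)-one
Product: 22 (5R)-3-[2,5-bis(methoxymethoxy)phenyl]-8-[(3E)-5-(tert-butyldimethylsilyloxy)-4-methylpent-3-en-1-yl]-2,6-dioxaspiro[4.6]undeca-3,8-dien-1-one, via furanolate anion 21 (not isolated)
Conditions: O-allyl-N-(9-anthracenylmethyl)cinchoninium or -cinchonidinium bromide (10 mol %, the pseudo-enantiomer that delivers 5R), powdered Cs2CO3 (3 equiv), toluene (0.01 M), −20 °C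
Reagents that add atoms: none
Why: Proposed new method: carbonate at the solid–liquid interface removes the furanone C5–H (benzylic, allylic and γ to the lactone carbonyl) from either enantiomer of 20, so both converge on one achiral aromatic 3-alkoxy-2-furanolate 21, which enters toluene as a tight ion pair with the chiral ammonium cation and whose α-carbon (the future C2, already bearing O1) displaces the tethered primary bromide at C3 by SN2. The closest known reaction types are the α-selective C-alkylation of butenolide dienolates and the enantioselective phase-transfer spiro-alkylation of oxindole enolates that carry a tethered halide; the 3-alkoxyfuranolate nucleophile and the seven-membered closure are new. The oxepine closes in the 7-(enolexo)-exo-tet mode, helped by the Z C5=C6 bond and the ether oxygen, which remove rotors and transannular H/H contacts from the chain. The new quaternary centre C2 is controlled only by the cation, whose anthracenylmethyl and quinoline walls should cover one face of the flat 5-aryl furanolate so that the O1–C7 tether must fold over the open face. Regioselectivity (α-carbon against γ-carbon or enolate oxygen) is secured by the tether, since attack through furanone C5 or through oxygen would need a bridged or nine-membered ring, and high dilution holds back intermolecular alkylation. The [2,3]-shift of the α-allyloxy enolate and E2 loss of HBr are the competing channels, and the low basicity of the aromatic furanolate, the weak insoluble base and the low temperature should keep both slow relative to closure.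

Step 12
Reactants: 22 (5R)-spirolactone TBS ether
Product: 23 (5R)-3-[2,5-bis(methoxymethoxy)phenyl]-8-[(3E)-5-hydroxy-4-methylpent-3-en-1-yl]-2,6-dioxaspiro[4.6]undeca-3,8-dien-1-one
Conditions: Et3N·3HF, THF, rt
Reagents that add atoms: none
Why: Fluoride-induced desilylation of the primary allylic TBS ether in a nearly neutral medium that leaves the MOM ethers and the enol lactone untouched.

Step 13
Reactants: 23 (5R)-spirolactone allylic alcohol; 24 (E)-p-coumaric acid
Product: 25 (2E)-5-{(5R)-3-[2,5-bis(methoxymethoxy)phenyl]-1-oxo-2,6-dioxaspiro[4.6]undeca-3,8-dien-8-yl}-2-methylpent-2-en-1-yl (2E)-3-(4-hydroxyphenyl)prop-2-enoate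
Conditions: PPh3, DIAD, THF, 0 °C to rt
Reagents that add atoms: none
Why: Mitsunobu esterification, in which only the carboxylic acid is acidic enough to protonate the betaine, so the free phenol needs no protection; the primary allylic oxyphosphonium ion is displaced by SN2 without allylic shift, and the neutral medium spares the enol lactone.

Step 14
Reactants: 25 spirolactone coumarate
Product: 27 (2R)-2-[2-(2,5-dihydroxyphenyl)-2-oxoethyl]-6-[(3E)-5-{[(2E)-3-(4-hydroxyphenyl)prop-2-enoyl]oxy}-4-methylpent-3-en-1-yl]-2,3,4,7-tetrahydrooxepine-2-carboxylic acid (target), via MOM-protected keto acid 26 (not isolated)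
Conditions: 2 M aq HCl–THF (1:2), 40 °C, argon
Reagents that add atoms: water, O
Why: Acid-catalysed hydrolysis, in which C-protonation of the electron-rich enol ester and addition of water give a 5-hydroxylactone that opens to γ-keto acid 26 and the two MOM acetals hydrolyse in the same medium; the ketone is therefore unveiled only under acid, where base-induced retro-oxa-Michael loss of O1 cannot scramble C2, and the absence of an alcohol cosolvent ensures that only water opens the lactone.

**Compound list**
1 | 2,5-dihydroxybenzaldehyde | O=Cc1cc(O)ccc1O | starting material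
2 | 2,5-bis(methoxymethoxy)benzaldehyde | O=Cc1cc(OCOC)ccc1OCOC | intermediate
3 | ethyl 2-(bromomethyl)acrylate | C=C(CBr)C(=O)OCC | starting material
4 | [2-(ethoxycarbonyl)allyl]zinc bromide | C=C(C[Zn]Br)C(=O)OCC | intermediate
5 | bromozinc alkoxide of ethyl 4-[2,5-bis(methoxymethoxy)phenyl]-4-hydroxy-2-methylidenebutanoate (racemic) | CCOC(=O)C(=C)CC(O[Zn]Br)c1cc(OCOC)ccc1OCOC | intermediate
6 | 5-[2,5-bis(methoxymethoxy)phenyl]-3-methylidenedihydrofuran-2(3H)-one (racemic) | C=C1CC(c2cc(OCOC)ccc2OCOC)OC1=O | intermediate
7 | 5-[2,5-bis(methoxymethoxy)phenyl]-3-hydroxy-3-(hydroxymethyl)dihydrofuran-2(3H)-one (diastereomer mixture, racemic) | OCC1(O)CC(c2cc(OCOC)ccc2OCOC)OC1=O | intermediate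
8 | 5-[2,5-bis(methoxymethoxy)phenyl]dihydrofuran-2,3-dione (racemic) | O=C1CC(c2cc(OCOC)ccc2OCOC)OC1=O | intermediate
9 | 5-[2,5-bis(methoxymethoxy)phenyl]-3-hydroxyfuran-2(5H)-one (racemic) | OC1=CC(c2cc(OCOC)ccc2OCOC)OC1=O | intermediate
10 | 5,6-dihydro-2H-pyran-2-one | O=C1C=CCCO1 | starting material
11 | trans-3,4-dibromotetrahydro-2H-pyran-2-one (racemic) | O=C1OCCC(Br)C1Br | intermediate
12 | 3-bromo-5,6-dihydro-2H-pyran-2-one | O=C1OCCC=C1Br | intermediate
13 | 5-bromo-2-methylpent-2-ene | CC(C)=CCCBr | starting material
14 | (4-methylpent-3-en-1-yl)zinc bromide | CC(C)=CCC[Zn]Br | intermediate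
15 | 3-(4-methylpent-3-en-1-yl)-5,6-dihydro-2H-pyran-2-one | CC(C)=CCCC1=CCCOC1=O | intermediate
16 | 3-[(3E)-5-hydroxy-4-methylpent-3-en-1-yl]-5,6-dihydro-2H-pyran-2-one | C/C(=C\CCC1=CCCOC1=O)CO | intermediate
17 | 3-[(3E)-5-(tert-butyldimethylsilyloxy)-4-methylpent-3-en-1-yl]-5,6-dihydro-2H-pyran-2-one | C/C(=C\CCC1=CCCOC1=O)CO[Si](C)(C)C(C)(C)C | intermediate
18 | (2Z)-2-[(3E)-5-(tert-butyldimethylsilyloxy)-4-methylpent-3-en-1-yl]pent-2-ene-1,5-diol | C/C(=C\CC/C(CO)=C/CCO)CO[Si](C)(C)C(C)(C)C | intermediate
19 | tert-butyl{[(2E,6Z)-9-bromo-6-(bromomethyl)-2-methylnona-2,6-dien-1-yl]oxy}dimethylsilane | C/C(=C\CC/C(CBr)=C/CCBr)CO[Si](C)(C)C(C)(C)C | intermediate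
20 | 3-{[(2Z)-5-bromo-2-[(3E)-5-(tert-butyldimethylsilyloxy)-4-methylpent-3-en-1-yl]pent-2-en-1-yl]oxy}-5-[2,5-bis(methoxymethoxy)phenyl]furan-2(5H)-one (racemic) | C/C(=C\CC/C(COC1=CC(c2cc(OCOC)ccc2OCOC)OC1=O)=C/CCBr)CO[Si](C)(C)C(C)(C)C | intermediate
21 | 3-alkoxy-5-aryl-2-furanolate anion derived from 20 (ion-paired with the chiral ammonium cation) | C/C(=C\CC/C(COc1cc(-c2cc(OCOC)ccc2OCOC)oc1[O-])=C/CCBr)CO[Si](C)(C)C(C)(C)C | intermediate
22 | (5R)-3-[2,5-bis(methoxymethoxy)phenyl]-8-[(3E)-5-(tert-butyldimethylsilyloxy)-4-methylpent-3-en-1-yl]-2,6-dioxaspiro[4.6]undeca-3,8-dien-1-one | C/C(=C\CCC1=CCC[C@]2(C=C(c3cc(OCOC)ccc3OCOC)OC2=O)OC1)CO[Si](C)(C)C(C)(C)C | intermediate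
23 | (5R)-3-[2,5-bis(methoxymethoxy)phenyl]-8-[(3E)-5-hydroxy-4-methylpent-3-en-1-yl]-2,6-dioxaspiro[4.6]undeca-3,8-dien-1-one | C/C(=C\CCC1=CCC[C@]2(C=C(c3cc(OCOC)ccc3OCOC)OC2=O)OC1)CO | intermediate
24 | (E)-p-coumaric acid | O=C(O)/C=C/c1ccc(O)cc1 | starting material
25 | p-coumarate ester of 23 (free phenol, enol lactone and MOM ethers intact) | C/C(=C\CCC1=CCC[C@]2(C=C(c3cc(OCOC)ccc3OCOC)OC2=O)OC1)COC(=O)/C=C/c1ccc(O)cc1 | intermediate
26 | (2R)-2-{2-[2,5-bis(methoxymethoxy)phenyl]-2-oxoethyl}-6-[(3E)-5-{[(2E)-3-(4-hydroxyphenyl)prop-2-enoyl]oxy}-4-methylpent-3-en-1-yl]-2,3,4,7-tetrahydrooxepine-2-carboxylic acid | C/C(=C\CCC1=CCC[C@@](CC(=O)c2cc(OCOC)ccc2OCOC)(C(=O)O)OC1)COC(=O)/C=C/c1ccc(O)cc1 | intermediate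
27 | (2R)-2-[2-(2,5-dihydroxyphenyl)-2-oxoethyl]-6-[(3E)-5-{[(2E)-3-(4-hydroxyphenyl)prop-2-enoyl]oxy}-4-methylpent-3-en-1-yl]-2,3,4,7-tetrahydrooxepine-2-carboxylic acid | C/C(=C\CCC1=CCC[C@@](CC(=O)c2cc(O)ccc2O)(C(=O)O)OC1)COC(=O)/C=C/c1ccc(O)cc1 | target

Total step count: 14. Longest linear sequence: 11 steps (10 to 27, steps 4–14).

**Steps most likely to fail**

Step 11. The ion pair may discriminate poorly between the two faces of the flat furanolate because the seven-membered transition state is flexible. Slow closure would also give E2 loss of HBr or the [2,3]-shift time to intervene.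
- Fallback: set out from 20 and give up catalyst control.
- Cs2CO3 in DMF at high dilution and rt should give the racemic spirolactone F1. This is an ordinary intramolecular α-C-alkylation of a butenolide dienolate, a known reaction type, run in a polar medium that speeds SN2 closure.
- Preparative chromatography on a chiral stationary phase then divides F1 into 22 and the (5S)-spirolactone F2, which is discarded.
- The route is rejoined at 22.

Step 14. The less labile MOM ether needs time in warm mineral acid. During that time several processes may intervene: ionisation or allylic transposition of the coumarate, hydration of the trisubstituted alkenes, attack of released formaldehyde on the free phenols, and acid-catalysed β-elimination of O1 with loss of configuration at C2.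
- Fallback: set out from 25 and separate the two unmaskings.
- TMSOTf and 2,2′-bipyridyl in CH2Cl2 at 0 °C, followed by water, should give the hydroquinone enol lactone F3. Under these non-acidic conditions aromatic MOM ethers are exchanged for aryl silyl ethers through a bipyridinium salt and are hydrolysed on work-up.
- AcOH–THF–H2O at rt then hydrolyses only the enol ester and delivers 27.

Step 9. Once one hydroxyl is activated, the Z ene-1,5-diol may cyclodehydrate to a 3,6-dihydro-2H-pyran. Bromide exchange through SN2′ may also scramble the geometry of the allylic bromide.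
- Fallback: set out from 18 and activate the two hydroxyls one after the other.
- Corey–Kim-type chlorination (NCS, Me2S, CH2Cl2, −20 to 0 °C) converts only the allylic hydroxyl and should give the chloro alcohol F4.
- O-Alkylation of 9 with F4 (K2CO3, NaI cat., acetone) gives the ether alcohol F5, in which no activated allylic centre remains.
- A single Appel bromination of F5 gives 20, so that 19 and step 10 are bypassed.

Further compounds
F1 | step 11 | racemic 3-[2,5-bis(methoxymethoxy)phenyl]-8-[(3E)-5-(tert-butyldimethylsilyloxy)-4-methylpent-3-en-1-yl]-2,6-dioxaspiro[4.6]undeca-3,8-dien-1-one | C/C(=C\CCC1=CCCC2(C=C(c3cc(OCOC)ccc3OCOC)OC2=O)OC1)CO[Si](C)(C)C(C)(C)C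
F2 | step 11 | (5S)-enantiomer of 22 | C/C(=C\CCC1=CCC[C@@]2(C=C(c3cc(OCOC)ccc3OCOC)OC2=O)OC1)CO[Si](C)(C)C(C)(C)C
F3 | step 14 | p-coumarate of (5R)-3-(2,5-dihydroxyphenyl)-8-[(3E)-5-hydroxy-4-methylpent-3-en-1-yl]-2,6-dioxaspiro[4.6]undeca-3,8-dien-1-one | C/C(=C\CCC1=CCC[C@]2(C=C(c3cc(O)ccc3O)OC2=O)OC1)COC(=O)/C=C/c1ccc(O)cc1
F4 | step 9 | (3Z,7E)-9-(tert-butyldimethylsilyloxy)-4-(chloromethyl)-8-methylnona-3,7-dien-1-ol | C/C(=C\CC/C(CCl)=C/CCO)CO[Si](C)(C)C(C)(C)C
F5 | step 9 | 3-{[(2Z)-5-hydroxy-2-[(3E)-5-(tert-butyldimethylsilyloxy)-4-methylpent-3-en-1-yl]pent-2-en-1-yl]oxy}-5-[2,5-bis(methoxymethoxy)phenyl]furan-2(5H)-one (racemic) | C/C(=C\CC/C(COC1=CC(c2cc(OCOC)ccc2OCOC)OC1=O)=C/CCO)CO[Si](C)(C)C(C)(C)C
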